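**Plan**

- The retrosynthesis first cuts the two ester C(=O)–O bonds on the central ring. The two free central hydroxyls are traced back to the carbonyls of a 2,5-diacyloxy-1,4-benzoquinone, which leads to 4,4'-di-O-benzylatromentin, 3-phenylpropanoyl chloride and (S)-3-(benzyloxy)butanoyl chloride.
- Next, in each outer ring the C2'–C3' and C6'–C1' bonds are cut. Each outer ring is a 4-hydroxyphenyl group whose C4' hydroxyl is para to C1', the carbon bonded to the central ring. This is the pattern a 1-methoxy-3-silyloxybutadiene lays down across a C≡C bond, here an ethynyl group on a 3,6-dimethoxy-1,4-benzoquinone.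
- Last, the two quinone–alkyne C–C bonds are cut to 2,5-dibromo-3,6-dimethoxy-1,4-benzoquinone (from bromanil) and an alkynylstannane.
- Forward: the central ring is bought as a quinone, and both outer benzene rings arise together in one operation by double [4+2] cycloaddition and aromatisation. The phenols are then benzylated, the enolic hydroxyls unmasked and acylated one after the other, and one hydrogenation reduces the quinone and removes three benzyl groups.
- The only stereocentre (S, C3 of the hydroxybutanoate) is bought with ethyl (S)-3-hydroxybutanoate and never becomes a reacting centre.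

Key step: step 4

Assumption: in the twofold reactions at the two equivalent sites of the centrosymmetric core (steps 1–6) both sites react in the same flask, and the half-converted species are not numbered.

**Route**

Step 1
Reactants: 1 bromanil (2,3,5,6-tetrabromo-1,4-benzoquinone)
Product: 2 2,5-dibromo-3,6-dimethoxy-1,4-benzoquinone
Conditions: NaOMe (2.1 equiv), MeOH, 0 °C → rt
Reagents that add atoms: sodium methoxide, C[O-].[Na+]
Why: Twofold addition–elimination (vinylogous acyl substitution) of methoxide on the tetrahaloquinone should stop at the 2,5-disubstituted stage, because each methoxy group turns its half of the quinone into a vinylogous ester that resists further attack.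

Step 2
Reactants: 2 2,5-dibromo-3,6-dimethoxy-1,4-benzoquinone; 3 tributyl[(trimethylsilyl)ethynyl]stannane (2.3 equiv)
Product: 4 2,5-dimethoxy-3,6-bis[(trimethylsilyl)ethynyl]-1,4-benzoquinone
Conditions: Pd(PPh3)4 (5 mol %), CuI (10 mol %), 1,4-dioxane, 70 °C, Ar
Reagents that add atoms: none
Why: Stille coupling, in which the β-bromo enone C–Br bonds of the quinone undergo fast oxidative addition and the alkynyl group is the most readily transferred group on tin, under neutral conditions that avoid the amine of a Sonogashira coupling, which would add to the quinone.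

Step 3
Reactants: 4 2,5-dimethoxy-3,6-bis[(trimethylsilyl)ethynyl]-1,4-benzoquinone
Product: 5 2,5-diethynyl-3,6-dimethoxy-1,4-benzoquinone
Conditions: TBAF (2.1 equiv), AcOH (2.5 equiv), THF, −78 → −20 °C; short cold silica plug; used at once as a solution, dark
Reagents that add atoms: none
Why: Fluoride-mediated protodesilylation of an alkynylsilane, made especially easy by the electron-poor quinone, with the acetic acid buffer protonating the acetylide at once so that the medium stays non-basic and the electrophilic quinone is spared.

Step 4
Reactants: 5 2,5-diethynyl-3,6-dimethoxy-1,4-benzoquinone; 6 (E)-1-methoxy-3-(trimethylsilyloxy)buta-1,3-diene (3 equiv)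
Product: 9 2,5-bis(4-hydroxyphenyl)-3,6-dimethoxy-1,4-benzoquinone, via double cycloadduct 7 (not isolated), via bis(aryl silyl ether) 8 (not isolated)
Conditions: PhMe, 0 → 50 °C, Ar, dark; then 1 M aq. HCl, THF, rt
Reagents that add atoms: none
Why: Proposed new method: each ethynyl group is the far end of a cross-conjugated acceptor (O=C–C(OMe)=C–C≡CH), so the nucleophilic CH2 terminus of the diene should bond to the terminal alkyne carbon (new C2'–C3' bond) and the methoxy-bearing terminus to the internal alkyne carbon (new C6'–C1' bond), either in an asynchronous concerted [4+2] cycloaddition or by a vinylogous Mukaiyama–Michael addition followed by closure of the allenolate onto the oxocarbenium carbon. The closest known reaction type is the Diels–Alder reaction of 1-alkoxy-3-silyloxybutadienes with acetylenic ketones and esters, which after loss of alcohol gives para-acylphenols; an alkyne activated only through a quinone C=C bond has not been shown to react in this way. Each of the two outer six-membered rings closes by an intermolecular [4+2] in which four carbons come from the diene and two from the alkyne, and the 1,4-cyclohexadiene rings of 7 then lose methanol in an aromatisation-driven 1,4-elimination to give 8, whose silyl ethers are hydrolysed in the same acidic work-up. No stereocentre is set, since the CH(OMe) carbons of 7 form without control and become sp2 on aromatisation. The step needs regioselectivity, so that the oxygen ends up at C4' para to the biaryl bond, and this is secured by the polarity match just described and by the low steric demand of the terminal alkyne carbon; it also needs chemoselectivity for the alkynes over the ring C=C bonds, which is secured because both ring C=C bonds are tetrasubstituted and deactivated as vinylogous esters by their methoxy groups.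

Step 5
Reactants: 9 2,5-bis(4-hydroxyphenyl)-3,6-dimethoxy-1,4-benzoquinone
Product: 10 2,5-bis[4-(benzyloxy)phenyl]-3,6-dimethoxy-1,4-benzoquinone
Conditions: BnBr (2.4 equiv), K2CO3, DMF, rt
Reagents that add atoms: benzyl bromide, BrCc1ccccc1
Why: Williamson ether synthesis at the two phenols, the only acidic sites, with carbonate in dry DMF supplying no hydroxide so that the vinylogous methyl esters of the quinone are left alone.

Step 6
Reactants: 10 2,5-bis[4-(benzyloxy)phenyl]-3,6-dimethoxy-1,4-benzoquinone
Product: 11 2,5-bis[4-(benzyloxy)phenyl]-3,6-dihydroxy-1,4-benzoquinone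
Conditions: 2 M aq. NaOH, 1,4-dioxane, 50 °C; then 1 M HCl
Reagents that add atoms: sodium hydroxide, [Na+].[OH-]
Why: The methoxy groups are vinylogous methyl esters, so hydroxide should cleave them by conjugate addition–elimination (vinylogous saponification) to the stable bis-enolate, while the aryl benzyl ethers are inert to aqueous base.

Step 7
Reactants: 11 2,5-bis[4-(benzyloxy)phenyl]-3,6-dihydroxy-1,4-benzoquinone; 12 3-phenylpropanoyl chloride (1.0 equiv, slow addition)
Product: 13 2,5-bis[4-(benzyloxy)phenyl]-4-hydroxy-3,6-dioxocyclohexa-1,4-dien-1-yl 3-phenylpropanoate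
Conditions: pyridine (3 equiv), THF, −20 °C
Reagents that add atoms: none
Why: O-Acylation of a vinylogous carboxylic acid with an acid chloride in the presence of pyridine; the two hydroxyls are equivalent by symmetry, so one equivalent of 12 added slowly in the cold should give mainly the mono-ester, to be separated from recyclable 11 and the bis-ester.

Step 8
Reactants: 14 ethyl (S)-3-hydroxybutanoate
Product: 15 ethyl (S)-3-(benzyloxy)butanoate
Conditions: benzyl 2,2,2-trichloroacetimidate (1.3 equiv), TfOH (5 mol %), CH2Cl2/cyclohexane, 0 °C → rt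
Reagents that add atoms: benzyl 2,2,2-trichloroacetimidate, N=C(OCc1ccccc1)C(Cl)(Cl)Cl
Why: Acid-catalysed O-benzylation with the trichloroacetimidate avoids the basic conditions under which a β-hydroxy ester undergoes retro-aldol cleavage or elimination, and it forms the O–CH2Ph bond without touching the C3–O bond, so C3 stays S.

Step 9
Reactants: 15 ethyl (S)-3-(benzyloxy)butanoate
Product: 16 (S)-3-(benzyloxy)butanoic acid
Conditions: LiOH·H2O, THF/H2O, 0 °C → rt; then 1 M HCl
Reagents that add atoms: lithium hydroxide, [Li+].[OH-]
Why: Saponification of the ethyl ester at or below room temperature, where C3 is not acidic and E1cB loss of benzyl alcohol from the β-alkoxy ester should not compete.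

Step 10
Reactants: 16 (S)-3-(benzyloxy)butanoic acid
Product: 17 (S)-3-(benzyloxy)butanoyl chloride
Conditions: (COCl)2 (1.5 equiv), DMF (cat.), CH2Cl2, 0 °C → rt; evaporated and used crude
Reagents that add atoms: oxalyl chloride, O=C(Cl)C(=O)Cl
Why: Acid chloride formation through the chloroiminium species from oxalyl chloride and catalytic DMF, under conditions that leave the benzyl ether and the stereocentre untouched.

Step 11
Reactants: 13 2,5-bis[4-(benzyloxy)phenyl]-4-hydroxy-3,6-dioxocyclohexa-1,4-dien-1-yl 3-phenylpropanoate; 17 (S)-3-(benzyloxy)butanoyl chloride (1.5 equiv)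
Product: 18 2,5-bis[4-(benzyloxy)phenyl]-3,6-dioxo-4-[(3-phenylpropanoyl)oxy]cyclohexa-1,4-dien-1-yl (S)-3-(benzyloxy)butanoate
Conditions: pyridine (3 equiv), CH2Cl2, 0 °C
Reagents that add atoms: none
Why: Second O-acylation of the remaining enolic hydroxyl, run with an excess of the acid chloride and only the weak base pyridine at 0 °C, so that acylation by 17 should outrun acyl transfer between acyloxyquinone molecules and the β-benzyloxy group should not be eliminated.

Step 12
Reactants: 18 2,5-bis[4-(benzyloxy)phenyl]-3,6-dioxo-4-[(3-phenylpropanoyl)oxy]cyclohexa-1,4-dien-1-yl (S)-3-(benzyloxy)butanoate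
Product: 20 2,5-dihydroxy-3,6-bis(4-hydroxyphenyl)-4-[(3-phenylpropanoyl)oxy]phenyl (S)-3-hydroxybutanoate (CNP0296884.1), via hydroquinone tribenzyl ether 19 (not isolated)
Conditions: H2 (1 atm), Pd(OH)2/C, EtOAc, rt; filtered and concentrated under Ar
Reagents that add atoms: none
Why: Catalytic hydrogenation should first reduce the quinone to the hydroquinone, turning the two carbonyls into the free central hydroxyls, and then hydrogenolyse the two aryl benzyl ethers and the one alkyl benzyl ether, while the neutral aprotic medium gives the esters no occasion to migrate to the neighbouring hydroxyls or to be solvolysed.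

**Compound list**

1 | bromanil (2,3,5,6-tetrabromo-1,4-benzoquinone) | O=C1C(Br)=C(Br)C(=O)C(Br)=C1Br | starting material
2 | 2,5-dibromo-3,6-dimethoxy-1,4-benzoquinone | COC1=C(Br)C(=O)C(OC)=C(Br)C1=O | intermediate
3 | tributyl[(trimethylsilyl)ethynyl]stannane | CCCC[Sn](CCCC)(CCCC)C#C[Si](C)(C)C | starting material
4 | 2,5-dimethoxy-3,6-bis[(trimethylsilyl)ethynyl]-1,4-benzoquinone | COC1=C(C#C[Si](C)(C)C)C(=O)C(OC)=C(C#C[Si](C)(C)C)C1=O | intermediate
5 | 2,5-diethynyl-3,6-dimethoxy-1,4-benzoquinone | COC1=C(C#C)C(=O)C(OC)=C(C#C)C1=O | intermediate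
6 | (E)-1-methoxy-3-(trimethylsilyloxy)buta-1,3-diene | CO/C=C/C(=C)O[Si](C)(C)C | starting material
7 | 2,5-dimethoxy-3,6-bis[6-methoxy-4-(trimethylsilyloxy)cyclohexa-1,4-dien-1-yl]-1,4-benzoquinone (double cycloadduct; mixture of diastereomers at the two CH(OMe) carbons) | COC1=C(C2=CCC(O[Si](C)(C)C)=CC2OC)C(=O)C(OC)=C(C2=CCC(O[Si](C)(C)C)=CC2OC)C1=O | intermediate
8 | 2,5-dimethoxy-3,6-bis[4-(trimethylsilyloxy)phenyl]-1,4-benzoquinone | COC1=C(c2ccc(O[Si](C)(C)C)cc2)C(=O)C(OC)=C(c2ccc(O[Si](C)(C)C)cc2)C1=O | intermediate
9 | 2,5-bis(4-hydroxyphenyl)-3,6-dimethoxy-1,4-benzoquinone (atromentin 2,5-di-O-methyl ether) | COC1=C(c2ccc(O)cc2)C(=O)C(OC)=C(c2ccc(O)cc2)C1=O | intermediate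
10 | 2,5-bis[4-(benzyloxy)phenyl]-3,6-dimethoxy-1,4-benzoquinone | COC1=C(c2ccc(OCc3ccccc3)cc2)C(=O)C(OC)=C(c2ccc(OCc3ccccc3)cc2)C1=O | intermediate
11 | 2,5-bis[4-(benzyloxy)phenyl]-3,6-dihydroxy-1,4-benzoquinone | OC1=C(c2ccc(OCc3ccccc3)cc2)C(=O)C(O)=C(c2ccc(OCc3ccccc3)cc2)C1=O | intermediate
12 | 3-phenylpropanoyl chloride | O=C(Cl)CCc1ccccc1 | starting material
13 | 2,5-bis[4-(benzyloxy)phenyl]-4-hydroxy-3,6-dioxocyclohexa-1,4-dien-1-yl 3-phenylpropanoate | O=C(CCc1ccccc1)OC1=C(c2ccc(OCc3ccccc3)cc2)C(=O)C(O)=C(c2ccc(OCc3ccccc3)cc2)C1=O | intermediate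
14 | ethyl (S)-3-hydroxybutanoate | C[C@H](O)CC(=O)OCC | starting material
15 | ethyl (S)-3-(benzyloxy)butanoate | C[C@H](OCc1ccccc1)CC(=O)OCC | intermediate
16 | (S)-3-(benzyloxy)butanoic acid | C[C@H](OCc1ccccc1)CC(=O)O | intermediate
17 | (S)-3-(benzyloxy)butanoyl chloride | C[C@H](OCc1ccccc1)CC(=O)Cl | intermediate
18 | 2,5-bis[4-(benzyloxy)phenyl]-3,6-dioxo-4-[(3-phenylpropanoyl)oxy]cyclohexa-1,4-dien-1-yl (S)-3-(benzyloxy)butanoate | C[C@H](OCc1ccccc1)CC(=O)OC1=C(c2ccc(OCc3ccccc3)cc2)C(=O)C(OC(=O)CCc2ccccc2)=C(c2ccc(OCc3ccccc3)cc2)C1=O | intermediate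
19 | 2,5-bis[4-(benzyloxy)phenyl]-3,6-dihydroxy-4-[(3-phenylpropanoyl)oxy]phenyl (S)-3-(benzyloxy)butanoate (hydroquinone tribenzyl ether) | C[C@H](OCc1ccccc1)CC(=O)Oc1c(O)c(-c2ccc(OCc3ccccc3)cc2)c(OC(=O)CCc2ccccc2)c(O)c1-c1ccc(OCc2ccccc2)cc1 | intermediate
20 | 2,5-dihydroxy-3,6-bis(4-hydroxyphenyl)-4-[(3-phenylpropanoyl)oxy]phenyl (S)-3-hydroxybutanoate (CNP0296884.1) | C[C@H](O)CC(=O)Oc1c(O)c(-c2ccc(O)cc2)c(OC(=O)CCc2ccccc2)c(O)c1-c1ccc(O)cc1 | target

**Count**

Total steps: 12. Longest linear sequence: 9 steps (steps 1–7, 11, 12); the side chain (steps 8–10) joins at step 11.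

**Steps most likely to fail**

1. Step 4 (the proposed new method). The ethynylquinone may oligomerise, or the diene may react as a plain silyl enol ether at a quinone carbonyl or add with the opposite orientation, faster than the wanted double cycloaddition. The second cycloaddition may also stall once the first aryl group has made the quinone less electron-poor. The fallback uses known chemistry and attaches the outer rings ready-made. It sets out from 2: a twofold Suzuki–Miyaura coupling with commercial 4-(benzyloxy)phenylboronic acid (Pd(PPh3)4, K3PO4, 1,4-dioxane, 90 °C) should give 10 directly. It comes back to the route at 10 and replaces steps 2–5; no compound outside the list is made (F0).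

2. Step 3. During C–Si cleavage, fluoride or acetate may add in conjugate fashion to the newly freed, quinone-activated terminal alkyne, or the terminal ethynylquinone may oligomerise on handling. The fallback moves all alkyne chemistry to the hydroquinone dimethyl ether oxidation level and releases the quinone last. It sets out from 2, which is reduced with Na2S2O4 (EtOAc/H2O) to 2,5-dibromo-3,6-dimethoxybenzene-1,4-diol F1 and methylated (MeI, K2CO3, acetone, reflux) to 1,4-dibromo-2,3,5,6-tetramethoxybenzene F2. Sonogashira coupling with ethynyltrimethylsilane (Pd(PPh3)2Cl2, CuI, i-Pr2NH, 80 °C) should give 1,4-bis[(trimethylsilyl)ethynyl]-2,3,5,6-tetramethoxybenzene F3. K2CO3 in MeOH then frees the stable, unactivated 1,4-diethynyl-2,3,5,6-tetramethoxybenzene F4. Oxidative demethylation with ceric ammonium nitrate (MeCN/H2O, 0 °C) should deliver the quinone under acidic, non-nucleophilic conditions just before the cycloaddition. The fallback comes back to the route at 5.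

3. Step 7. Over-acylation and acyl transfer between acyloxyquinone molecules may leave the mono-ester as only one part of a statistical mixture. The fallback replaces mono-acylation by exhaustive acylation followed by a self-limiting mono-deacylation. It sets out from 11, which is treated with excess 12 (pyridine, CH2Cl2, 0 °C → rt) to give the symmetric 2,5-bis[4-(benzyloxy)phenyl]-3,6-bis[(3-phenylpropanoyl)oxy]-1,4-benzoquinone F5. One ester is then cleaved with one equivalent of LiOH (THF/H2O, 0 °C; then dilute HCl). After loss of the first acyl group the hydroxyquinone is an anion and the remaining vinylogous anhydride is much less electrophilic, so the cleavage should stop at the mono-ester. The fallback comes back to the route at 13.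

**Further compounds**

F0 | step 4 | none | none
F1 | step 3 | 2,5-dibromo-3,6-dimethoxybenzene-1,4-diol | COc1c(Br)c(O)c(OC)c(Br)c1O
F2 | step 3 | 1,4-dibromo-2,3,5,6-tetramethoxybenzene | COc1c(Br)c(OC)c(OC)c(Br)c1OC
F3 | step 3 | 1,4-bis[(trimethylsilyl)ethynyl]-2,3,5,6-tetramethoxybenzene | COc1c(C#C[Si](C)(C)C)c(OC)c(OC)c(C#C[Si](C)(C)C)c1OC
F4 | step 3 | 1,4-diethynyl-2,3,5,6-tetramethoxybenzene | COc1c(C#C)c(OC)c(OC)c(C#C)c1OC
F5 | step 7 | 2,5-bis[4-(benzyloxy)phenyl]-3,6-bis[(3-phenylpropanoyl)oxy]-1,4-benzoquinone | O=C(CCc1ccccc1)OC1=C(c2ccc(OCc3ccccc3)cc2)C(=O)C(OC(=O)CCc2ccccc2)=C(c2ccc(OCc3ccccc3)cc2)C1=O
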